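**Retrosynthetic overview**
- Target ⇒ Mizoroki–Heck union (C8–C9) of (S)-linalool with the (E)-vinyl iodide of the bromohydrin ring.
- Vinyl iodide ⇒ isopropenyl bromohydrin (cross-metathesis with vinyl-Bpin, then iododeboronation).
- Bromohydrin ring (the only carbocycle) ⇒ bromonium-triggered, ring-contracting 1,2-shift (C6 migrates from B to C1) in a seven-membered cyclic alkenyl borate, then C–B oxidation ⇒ acyclic (Z)-vinyl iodide/alkyl iodide.
- Diiodide ⇒ (S)-4-isopropenyl-δ-valerolactone (DIBAL, Stork–Zhao, Appel) ⇒ Rh-catalysed asymmetric 1,4-addition to 5,6-dihydro-2H-pyran-2-one.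
- (S)-Linalool ⇒ lithiation–borylation (stereospecific 1,2-boronate shift) of (R)-but-3-en-2-yl carbamate with homoprenyl-Bpin. Ring order: transient boracycloheptene first, contracted to the cyclohexane.

Assumption: the SMILES is read as the (1R,2S,4S) ring (OH, Br and side chain all cis; Br equatorial, OH axial) with a (6S) carbinol and a (2E,4E)-diene.

**Step 1**
Reactants: 1 5,6-dihydro-2H-pyran-2-one; 2 potassium trifluoro(prop-1-en-2-yl)borate
Product: 3 (4S)-4-(prop-1-en-2-yl)oxan-2-one
Conditions: [Rh(cod)2]BF4 (3 mol%), (S)-BINAP (3.3 mol%), toluene/H2O 10:1, 100 °C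
Reagents that add atoms: none
Why: Hayashi–Miyaura Rh-catalysed asymmetric 1,4-addition, in which the (S)-BINAP–Rh-alkenyl adds to one enantioface of the unsaturated lactone and sets the (S) centre that becomes ring C4.

**Step 2**
Reactants: 3 (4S)-4-(prop-1-en-2-yl)oxan-2-one
Product: 4 (4S)-4-(prop-1-en-2-yl)oxan-2-ol (anomer mixture)
Conditions: DIBAL-H (1.1 equiv), CH2Cl2, −78 °C; Rochelle salt work-up
Reagents that add atoms: none
Why: Partial DIBAL reduction of a lactone stops at the lactol at −78 °C and does not touch the β-stereocentre.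

**Step 3**
Reactants: 4 (4S)-4-(prop-1-en-2-yl)oxan-2-ol
Product: 5 (3R,5Z)-6-iodo-3-(prop-1-en-2-yl)hept-5-en-1-ol
Conditions: EtPPh3I, n-BuLi, THF; I2, −78 °C; NaHMDS, −20 °C; then 4, −78 → −20 °C
Reagents that add atoms: ethyltriphenylphosphonium iodide CC[P+](c1ccccc1)(c1ccccc1)c1ccccc1.[I-]; iodine II
Why: Stork–Zhao olefination (Wittig reaction of the α-iodoethylidene ylide with the open hydroxy-aldehyde form) gives the (Z)-2-iodoalkene with iodine cis to the chain, the geometry needed to place boron in a seven-membered ring later.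

**Step 4**
Reactants: 5 (3R,5Z)-6-iodo-3-(prop-1-en-2-yl)hept-5-en-1-ol
Product: 6 (2Z,5R)-2,7-diiodo-5-(prop-1-en-2-yl)hept-2-ene
Conditions: I2, PPh3, imidazole, CH2Cl2, 0 °C → rt
Reagents that add atoms: iodine II
Why: Appel iodination of the primary alcohol, with the vinyl iodide and the 1,1-disubstituted alkene inert.

**Step 5**
Reactants: 6 (2Z,5R)-2,7-diiodo-5-(prop-1-en-2-yl)hept-2-ene
Product: 10 (1R,2S,4S)-2-bromo-1-methyl-4-(prop-1-en-2-yl)cyclohexan-1-ol, via dilithio diene 7 (not isolated), via cyclic borate complex 8 (not isolated), via bromo boronic ester 9 (not isolated)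
Conditions: t-BuLi (4.2 equiv), Et2O/pentane, −78 °C; i-PrOBpin (1.0 equiv), 0.02 M, −78 → 0 °C; THF, NBS (1.05 equiv), −78 °C; NaBO3·4H2O, THF/H2O, 0 °C → rt
Reagents that add atoms: N-bromosuccinimide O=C1CCC(=O)N1Br; sodium perborate [Na+].[O-]B1OO1; 2-isopropoxy-4,4,5,5-tetramethyl-1,3,2-dioxaborolane CC(C)OB1OC(C)(C)C(C)(C)O1 (boron present in 8 and 9 only)
Why: Proposed new method: double I/Li exchange and borylation tie C1 (alkenyl) and C6 (alkyl) to one boron in a seven-membered cyclic alkenyl ate complex, NBS forms a bromonium at C2 and ring carbon C6 makes a stereospecific anti 1,2-shift from boron to C1, contracting the boracycle to the cyclohexane in which C2–Br is antiperiplanar to the new C1–C6 bond (hence equatorial), boron is axial and cis to Br, and the C4 isopropenyl sits equatorial in the chair-like transition state so that (4S) dictates (1R,2S); with B and Br locked cis the usual Zweifel anti-elimination is blocked and perborate oxidises C–B to C–OH with retention; the closest known chemistry is the halogen-triggered 1,2-metallate rearrangement of alkenyl boronate complexes (Zweifel olefination) and the radical-induced ring contraction of cyclic alkenyl boronate complexes, neither of which has been run as a bromonium-induced six-ring-forming contraction intercepted by oxidation.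

**Step 6**
Reactants: 10 (1R,2S,4S)-2-bromo-1-methyl-4-(prop-1-en-2-yl)cyclohexan-1-ol
Product: 11 (1R,2S,4S)-2-bromo-1-methyl-4-[(E)-1-(4,4,5,5-tetramethyl-1,3,2-dioxaborolan-2-yl)prop-1-en-2-yl]cyclohexan-1-ol
Conditions: vinyl-Bpin (3 equiv), Hoveyda–Grubbs II (7.5 mol%), CH2Cl2, 40 °C
Reagents that add atoms: 4,4,5,5-tetramethyl-2-vinyl-1,3,2-dioxaborolane C=CB1OC(C)(C)C(C)(C)O1
Why: Olefin cross-metathesis of a 1,1-disubstituted alkene with vinyl-Bpin gives the trisubstituted alkenyl boronate with Bpin trans to the bulkier ring substituent (E), and the free OH and alkyl bromide are tolerated by the Ru carbene.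

**Step 7**
Reactants: 11 (1R,2S,4S)-2-bromo-1-methyl-4-[(E)-1-(4,4,5,5-tetramethyl-1,3,2-dioxaborolan-2-yl)prop-1-en-2-yl]cyclohexan-1-ol
Product: 12 (1R,2S,4S)-2-bromo-4-[(E)-1-iodoprop-1-en-2-yl]-1-methylcyclohexan-1-ol
Conditions: NIS (1.3 equiv), MeCN, 0 °C → rt, dark
Reagents that add atoms: N-iodosuccinimide O=C1CCC(=O)N1I
Why: Iododeboronation of an alkenyl boronate is an ipso substitution with retention of alkene geometry under neutral conditions that leave the bromohydrin untouched.

**Step 8**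
Reactants: 13 (R)-but-3-en-2-ol
Product: 14 (R)-but-3-en-2-yl N,N-diisopropylcarbamate
Conditions: i-Pr2NCOCl, Et3N, CH2Cl2, reflux
Reagents that add atoms: N,N-diisopropylcarbamoyl chloride CC(C)N(C(C)C)C(Cl)=O
Why: O-carbamoylation installs the directing and leaving group for lithiation–borylation without touching the stereocentre.

**Step 9**
Reactants: 15 5-bromo-2-methylpent-2-ene
Product: 17 4,4,5,5-tetramethyl-2-(4-methylpent-3-en-1-yl)-1,3,2-dioxaborolane, via homoprenylmagnesium bromide 16 (not isolated)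
Conditions: Mg, THF, rt; then i-PrOBpin, −78 °C → rt
Reagents that add atoms: 2-isopropoxy-4,4,5,5-tetramethyl-1,3,2-dioxaborolane CC(C)OB1OC(C)(C)C(C)(C)O1; magnesium [Mg] (in 16 only)
Why: Grignard formation and borylation with an alkoxyboronate is the standard route to a primary alkyl pinacol boronic ester.

**Step 10**
Reactants: 14 (R)-but-3-en-2-yl N,N-diisopropylcarbamate; 17 4,4,5,5-tetramethyl-2-(4-methylpent-3-en-1-yl)-1,3,2-dioxaborolane
Product: 21 (S)-linalool [(3S)-3,7-dimethylocta-1,6-dien-3-ol], via lithiated carbamate 18 (not isolated), via boronate complex 19 (not isolated), via tertiary boronic ester 20 (not isolated)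
Conditions: s-BuLi (1.2 equiv), TMEDA, Et2O, −78 °C; 17 (1.3 equiv), −78 °C; MgBr2·OEt2, −78 °C → rt; then 30% H2O2, 2 M NaOH, THF, 0 °C
Reagents that add atoms: hydrogen peroxide OO
Why: Lithiation–borylation of a secondary allylic carbamate (α-lithiation and borylation with retention, 1,2-metallate shift of homoprenyl with inversion at carbon, oxidation with retention) replaces the carbinol H by homoprenyl with net retention, so the (R)-carbamate gives the (S)-tertiary alcohol (the descriptor changes only because CH3 becomes lowest priority).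

**Step 11**
Reactants: 12 (1R,2S,4S)-2-bromo-4-[(E)-1-iodoprop-1-en-2-yl]-1-methylcyclohexan-1-ol; 21 (S)-linalool
Product: 22 (1R,2S,4S)-2-bromo-4-[(2E,4E,6S)-6-hydroxy-6,10-dimethylundeca-2,4,9-trien-2-yl]-1-methylcyclohexan-1-ol
Conditions: Pd(OAc)2 (5 mol%), Bu4NCl, NaHCO3, DMF, 45 °C; 21 (1.5 equiv)
Reagents that add atoms: none
Why: Mizoroki–Heck coupling under Jeffery conditions, where the alkenyl–Pd adds to the terminal CH2 of the vinyl carbinol and syn β-H elimination (possible only towards C9, since the carbinol carbon has no H) gives the new (E)-alkene with the vinyl iodide geometry retained.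

**Compound list**
1 | 5,6-dihydro-2H-pyran-2-one | O=C1C=CCCO1 | starting material
2 | potassium trifluoro(prop-1-en-2-yl)borate | [K+].CC(=C)[B-](F)(F)F | starting material
3 | (4S)-4-(prop-1-en-2-yl)oxan-2-one | CC(=C)[C@@H]1CC(=O)OCC1 | intermediate
4 | (4S)-4-(prop-1-en-2-yl)oxan-2-ol (anomer mixture) | CC(=C)[C@@H]1CC(O)OCC1 | intermediate
5 | (3R,5Z)-6-iodo-3-(prop-1-en-2-yl)hept-5-en-1-ol | CC(=C)[C@H](C/C=C(/C)I)CCO | intermediate
6 | (2Z,5R)-2,7-diiodo-5-(prop-1-en-2-yl)hept-2-ene | CC(=C)[C@H](C/C=C(/C)I)CCI | intermediate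
7 | (2E,5S)-2,7-dilithio-5-(prop-1-en-2-yl)hept-2-ene (Li on C2 cis to the chain) | CC(=C)[C@H](C/C=C(/C)[Li])CC[Li] | intermediate (not isolated)
8 | lithium (5S)-2-methyl-5-(prop-1-en-2-yl)-1,1-(pinacolato)borep-2-en-1-uide (seven-membered cyclic alkenyl/alkyl ate complex) | [Li+].CC1=CC[C@@H](C(C)=C)CC[B-]12OC(C)(C)C(C)(C)O2 | intermediate (not isolated)
9 | 2-[(1S,2S,4S)-2-bromo-1-methyl-4-(prop-1-en-2-yl)cyclohexyl]-4,4,5,5-tetramethyl-1,3,2-dioxaborolane | CC(=C)[C@H]1CC[C@@](C)(B2OC(C)(C)C(C)(C)O2)[C@@H](Br)C1 | intermediate (not isolated)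
10 | (1R,2S,4S)-2-bromo-1-methyl-4-(prop-1-en-2-yl)cyclohexan-1-ol | CC(=C)[C@H]1CC[C@@](C)(O)[C@@H](Br)C1 | intermediate
11 | (1R,2S,4S)-2-bromo-1-methyl-4-[(E)-1-(4,4,5,5-tetramethyl-1,3,2-dioxaborolan-2-yl)prop-1-en-2-yl]cyclohexan-1-ol | C/C(=C\B1OC(C)(C)C(C)(C)O1)[C@H]1CC[C@@](C)(O)[C@@H](Br)C1 | intermediate
12 | (1R,2S,4S)-2-bromo-4-[(E)-1-iodoprop-1-en-2-yl]-1-methylcyclohexan-1-ol | C/C(=C\I)[C@H]1CC[C@@](C)(O)[C@@H](Br)C1 | intermediate
13 | (R)-but-3-en-2-ol | C[C@@H](O)C=C | starting material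
14 | (R)-but-3-en-2-yl N,N-diisopropylcarbamate | C[C@@H](OC(=O)N(C(C)C)C(C)C)C=C | intermediate
15 | 5-bromo-2-methylpent-2-ene | CC(C)=CCCBr | starting material
16 | (4-methylpent-3-en-1-yl)magnesium bromide | CC(C)=CCC[Mg]Br | intermediate (not isolated)
17 | 4,4,5,5-tetramethyl-2-(4-methylpent-3-en-1-yl)-1,3,2-dioxaborolane | CC(C)=CCCB1OC(C)(C)C(C)(C)O1 | intermediate
18 | (R)-2-lithiobut-3-en-2-yl N,N-diisopropylcarbamate | C[C@@]([Li])(OC(=O)N(C(C)C)C(C)C)C=C | intermediate (not isolated)
19 | lithium boronate complex of 18 with 17 (B on the former C–Li carbon, retention) | [Li+].C[C@@]([B-]1(CCC=C(C)C)OC(C)(C)C(C)(C)O1)(OC(=O)N(C(C)C)C(C)C)C=C | intermediate (not isolated)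
20 | (R)-2-(3,7-dimethylocta-1,6-dien-3-yl)-4,4,5,5-tetramethyl-1,3,2-dioxaborolane | CC(C)=CCC[C@](C)(B1OC(C)(C)C(C)(C)O1)C=C | intermediate (not isolated)
21 | (S)-linalool, (3S)-3,7-dimethylocta-1,6-dien-3-ol | CC(C)=CCC[C@](C)(O)C=C | intermediate
22 | (1R,2S,4S)-2-bromo-4-[(2E,4E,6S)-6-hydroxy-6,10-dimethylundeca-2,4,9-trien-2-yl]-1-methylcyclohexan-1-ol | CC(C)=CCC[C@](C)(O)/C=C/C=C(\C)[C@H]1CC[C@@](C)(O)[C@@H](Br)C1 | target

**Totals**
Total steps: 11. Longest linear sequence: 8 (steps 1–7, then 11).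

**Three steps most likely to fail**

Step 5 (proposed new step). The risks are oligomeric rather than cyclic ate formation, a diastereomer ratio lower than the chair model predicts, and B/Br syn-elimination during oxidation. The fallback uses known chemistry, sets out from 5 and returns at 10. Appel chlorination (PPh3, CCl4) gives (2Z,5R)-7-chloro-2-iodo-5-(prop-1-en-2-yl)hept-2-ene F1. I/Li exchange with t-BuLi and intramolecular alkylation of the alkenyllithium on warming closes the ring to (S)-limonene, (4S)-1-methyl-4-(prop-1-en-2-yl)cyclohex-1-ene F2. mCPBA epoxidises the ring alkene to limonene 1,2-oxide (cis/trans mixture) F3. Dilute H2SO4 converges both epoxides on the trans-diaxial diol (1R,2R,4S)-1-methyl-4-(prop-1-en-2-yl)cyclohexane-1,2-diol F4. MsCl/pyridine selectively sulfonylates the secondary OH to (1R,2R,5S)-2-hydroxy-2-methyl-5-(prop-1-en-2-yl)cyclohexyl methanesulfonate F5. LiBr (acetone/DMF) then displaces the axial mesylate with inversion to give the equatorial bromide 10. The weak point of this fallback is epoxide closure by the anti tertiary OH in the last displacement.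

Step 3. The risks are a sluggish reaction of the lactol with the iodo-ylide and incomplete Z-selectivity; any (E)-iodide cannot close the seven-membered ate in step 5. The fallback sets out from 4 and returns at 10. Ramirez dibromo-olefination (CBr4, PPh3) gives (3R)-6,6-dibromo-3-(prop-1-en-2-yl)hex-5-en-1-ol F6. Pd-catalysed trans-selective Negishi methylation (MeZnCl, Pd(DPEphos)Cl2) gives (3R,5Z)-6-bromo-3-(prop-1-en-2-yl)hept-5-en-1-ol F7. Appel iodination gives (2Z,5R)-2-bromo-7-iodo-5-(prop-1-en-2-yl)hept-2-ene F8, which is taken through the step 5 conditions (Br/Li and I/Li exchange) to 10.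

Step 6. The risk is slow cross-metathesis of the α-branched 1,1-disubstituted alkene and E/Z erosion. The fallback sets out from 10 and returns at 11: a Pd-catalysed boryl-Heck reaction (B-chlorocatecholborane, Pd/phosphine, amine base, then pinacol) borylates the terminal vinylic C–H directly; new compounds: none F0.

**Further compounds**
F1 | step 5 | (2Z,5R)-7-chloro-2-iodo-5-(prop-1-en-2-yl)hept-2-ene | CC(=C)[C@H](C/C=C(/C)I)CCCl
F2 | step 5 | (S)-limonene, (4S)-1-methyl-4-(prop-1-en-2-yl)cyclohex-1-ene | CC(=C)[C@H]1CCC(C)=CC1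
F3 | step 5 | (4S)-limonene 1,2-oxide (cis/trans mixture) | CC(=C)[C@H]1CCC2(C)OC2C1
F4 | step 5 | (1R,2R,4S)-1-methyl-4-(prop-1-en-2-yl)cyclohexane-1,2-diol | CC(=C)[C@H]1CC[C@@](C)(O)[C@H](O)C1
F5 | step 5 | (1R,2R,5S)-2-hydroxy-2-methyl-5-(prop-1-en-2-yl)cyclohexyl methanesulfonate | CC(=C)[C@H]1CC[C@@](C)(O)[C@H](OS(C)(=O)=O)C1
F6 | step 3 | (3R)-6,6-dibromo-3-(prop-1-en-2-yl)hex-5-en-1-ol | CC(=C)[C@H](CC=C(Br)Br)CCO
F7 | step 3 | (3R,5Z)-6-bromo-3-(prop-1-en-2-yl)hept-5-en-1-ol | CC(=C)[C@H](C/C=C(/C)Br)CCO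
F8 | step 3 | (2Z,5R)-2-bromo-7-iodo-5-(prop-1-en-2-yl)hept-2-ene | CC(=C)[C@H](C/C=C(/C)Br)CCI
F0 | step 6 | none | none
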